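**Strategy**

1. Core numbering: C1 ketone, C2 nitrogen-bearing carbon, C3, C4 carbinol, C5 and C6 oxirane carbons (C6 beside the ketone). Retrosynthetic cuts, in order: the C–C bond between the first and second alkene of the lower triene (Stille), the N–C2 bond of the ring enamide (copper-catalysed amidation of a C2 iodide), then both oxirane C–O bonds (C5–O and C6–O).
2. Enabling feature: without the C2 nitrogen, C1 and C4 lie on a mirror plane of a 4-alkynyl-4-hydroxycyclohexa-2,5-dienone. The alkenes C2=C3 and C5=C6 are then enantiotopic, and one oxygen transfer to one of them, on the hydroxyl face, fixes C4, C5 and C6 together.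
3. Forward order: the carbocycle is bought as para-benzoquinone dimethyl monoketal and alkynylated; the oxirane is closed by desymmetrizing epoxidation; C2 iodination and C–N coupling attach the upper trienamide; desilylation, hydrostannation and Stille coupling attach the lower bromodienamide, whose cyclopentenone ring is bought as cyclopentane-1,3-dione.
4. Stereochemistry: C4, C5 and C6 come from the catalyst-controlled, hydroxyl-directed epoxidation; C8 of the upper chain from (R)-2-methylbutanoic acid; the E alkenes from ethyl sorbate, the Horner–Wadsworth–Emmons step, glutaconaldehyde potassium salt, syn hydrostannation and stereoretentive Stille coupling.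

Key step: step 3

Assumption: the sense of induction of the cinchona primary amine on this dienone cannot be predicted with certainty; the quinine-derived amine is written, and its quinidine-derived pseudoenantiomer is used instead if that is the one leading to the (1S,5R,6R) epoxy quinol.

**Route**

Step 1
Reactants: 1 ethynyl(trimethyl)silane (trimethylsilylacetylene); 2 4,4-dimethoxycyclohexa-2,5-dien-1-one (para-benzoquinone dimethyl monoketal)
Product: 4 4,4-dimethoxy-1-[(trimethylsilyl)ethynyl]cyclohexa-2,5-dien-1-ol, via lithium (trimethylsilyl)acetylide 3 (not isolated)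
Conditions: n-BuLi, THF, −78 °C; then 2, −78 °C; sat. aq. NH4Cl
Reagents that add atoms: none
Why: 1,2-addition of a lithium acetylide to the free ketone of a quinone monoketal; the hard acetylide attacks the carbonyl carbon rather than the enone β-positions, and the ketal masks the second carbonyl.

Step 2
Reactants: 4 4,4-dimethoxy-1-[(trimethylsilyl)ethynyl]cyclohexa-2,5-dien-1-ol
Product: 5 4-hydroxy-4-[(trimethylsilyl)ethynyl]cyclohexa-2,5-dien-1-one (achiral para-quinol)
Conditions: AcOH/H2O (1:9), acetone, rt
Reagents that add atoms: water, O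
Why: acid-catalysed ketal hydrolysis; the doubly allylic dimethyl ketal ionises to a stabilised oxocarbenium ion much faster than the tertiary carbinol, so mild aqueous acid should unveil the dienone without dienone–phenol rearrangement or loss of the silyl group.

Step 3
Reactants: 5 4-hydroxy-4-[(trimethylsilyl)ethynyl]cyclohexa-2,5-dien-1-one
Product: 6 (1S,5R,6R)-5-hydroxy-5-[(trimethylsilyl)ethynyl]-7-oxabicyclo[4.1.0]hept-3-en-2-one (syn epoxy quinol, oxirane and hydroxyl on the same face)
Conditions: 9-amino-9-deoxy-epi-quinine·2CF3CO2H (10 mol %), 30% aq. H2O2 (1.0 equiv, added slowly), 1,4-dioxane, 30 °C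
Reagents that add atoms: hydrogen peroxide, OO
Why: Proposed new method: the primary amine of the catalyst condenses with the C1 ketone to a cross-conjugated iminium ion, hydrogen peroxide held by the protonated quinuclidine and by a hydrogen bond to the C4 hydroxyl adds to C5 of one enantiotopic alkene, and the resulting enamine attacks the proximal peroxide oxygen from C6 with loss of water before hydrolysis frees the catalyst. The closest known reaction types are the cinchona primary amine salt/H2O2 epoxidation of cyclic enones (an asymmetric Weitz–Scheffer epoxidation by iminium activation), the hydroxyl-directed syn nucleophilic epoxidation of racemic para-quinols and organocatalytic desymmetrizations of 4,4-disubstituted cyclohexadienones. The oxirane closes by 3-exo-tet displacement at oxygen. C5 and C6 are set by the chiral ammonium catalyst, which selects the alkene, together with the C4 hydroxyl, which steers the peroxide to its own face; C4 becomes a stereocentre only through the choice between the two enantiotopic alkenes. The step needs enantiotopic-alkene selectivity (catalyst), syn facial selectivity (free C4 hydroxyl opposite a slim, non-coordinating silylalkyne) and mono-epoxidation (limiting peroxide, and the epoxy enone is a poorer iminium acceptor than the dienone). The flat, unhindered dienone should form the iminium ion readily and the silylalkyne is inert to peroxide.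

Step 4
Reactants: 6 (1S,5R,6R)-5-hydroxy-5-[(trimethylsilyl)ethynyl]-7-oxabicyclo[4.1.0]hept-3-en-2-one
Product: 7 (1S,5R,6R)-5-hydroxy-3-iodo-5-[(trimethylsilyl)ethynyl]-7-oxabicyclo[4.1.0]hept-3-en-2-one (α-iodo enone)
Conditions: I2, pyridine, CH2Cl2, 0 °C to rt; aq. Na2S2O3
Reagents that add atoms: iodine, II
Why: α-iodination of an enone by the Baylis–Hillman-type sequence (pyridine adds at C3, the enolate is iodinated at C2, pyridine is eliminated); only one enone remains, so iodine should enter at C2 alone, and the oxirane, tertiary alcohol and silylalkyne are inert to I2/pyridine.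

Step 5
Reactants: 8 ethyl (2E,4E)-hexa-2,4-dienoate (ethyl sorbate)
Product: 9 ethyl (2E,4E)-6-bromohexa-2,4-dienoate
Conditions: N-bromosuccinimide, AIBN (cat.), PhCF3, 85 °C
Reagents that add atoms: N-bromosuccinimide, O=C1CCC(=O)N1Br
Why: Wohl–Ziegler bromination; hydrogen abstraction from the terminal methyl gives a radical delocalised over the dienoate, which is brominated at the terminus so that the conjugated (2E,4E) system is kept.

Step 6
Reactants: 9 ethyl (2E,4E)-6-bromohexa-2,4-dienoate
Product: 10 ethyl (2E,4E)-6-(diethoxyphosphoryl)hexa-2,4-dienoate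
Conditions: P(OEt)3, neat, 130 °C, EtBr distilled off
Reagents that add atoms: triethyl phosphite, CCOP(OCC)OCC
Why: Michaelis–Arbuzov reaction; the phosphite displaces the primary allylic bromide and bromide dealkylates the phosphonium ion, with the diene geometry retained.

Step 7
Reactants: 11 (R)-2-methylbutanoic acid
Product: 12 (R)-2-methylbutan-1-ol
Conditions: LiAlH4, Et2O, 0 °C to rt; aqueous work-up
Reagents that add atoms: none
Why: hydride reduction of a carboxylic acid; the stereocentre is not enolisable at the carboxylate or alkoxide stage, so the R configuration should be carried through unchanged.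

Step 8
Reactants: 12 (R)-2-methylbutan-1-ol; 10 ethyl (2E,4E)-6-(diethoxyphosphoryl)hexa-2,4-dienoate
Product: 14 ethyl (2E,4E,6E,8R)-8-methyldeca-2,4,6-trienoate, via (R)-2-methylbutanal 13 (not isolated)
Conditions: Dess–Martin periodinane, CH2Cl2, 0 °C to rt; cold aq. NaHCO3 wash, dry; solution of 13 added to 10 + LiN(SiMe3)2, THF, −78 to 0 °C
Reagents that add atoms: none
Why: Dess–Martin oxidation followed by vinylogous Horner–Wadsworth–Emmons olefination; the non-basic oxidation and immediate low-temperature use of the α-branched aldehyde protect the R stereocentre, and the stabilised phosphonate anion reacts at its α-carbon to give the new 6E alkene.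

Step 9
Reactants: 14 ethyl (2E,4E,6E,8R)-8-methyldeca-2,4,6-trienoate
Product: 15 (2E,4E,6E,8R)-8-methyldeca-2,4,6-trienoic acid
Conditions: LiOH, THF/H2O, rt; then 1 M HCl to pH 3
Reagents that add atoms: lithium hydroxide, [Li+].[OH-]
Why: ester saponification by acyl–oxygen cleavage; the mild conditions leave the triene geometry and the remote C8 stereocentre untouched.

Step 10
Reactants: 15 (2E,4E,6E,8R)-8-methyldeca-2,4,6-trienoic acid
Product: 17 (2E,4E,6E,8R)-8-methyldeca-2,4,6-trienamide (upper fragment), via isobutyl carbonic mixed anhydride 16 (not isolated)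
Conditions: i-BuOCOCl, N-methylmorpholine, THF, −15 °C; then NH3 (aq.), −15 °C to rt
Reagents that add atoms: ammonia, N
Why: mixed carbonic anhydride amidation; ammonia attacks the acyl carbonyl of the activated acid in preference to the carbonate carbonyl and gives the primary amide without touching the triene.

Step 11
Reactants: 7 (1S,5R,6R)-5-hydroxy-3-iodo-5-[(trimethylsilyl)ethynyl]-7-oxabicyclo[4.1.0]hept-3-en-2-one; 17 (2E,4E,6E,8R)-8-methyldeca-2,4,6-trienamide
Product: 18 (2E,4E,6E,8R)-N-[(1S,5R,6R)-5-hydroxy-2-oxo-5-[(trimethylsilyl)ethynyl]-7-oxabicyclo[4.1.0]hept-3-en-3-yl]-8-methyldeca-2,4,6-trienamide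
Conditions: CuI (10 mol %, monovalent copper), MeNHCH2CH2NHMe (20 mol %), K2CO3, THF, 45 °C, argon, dark
Reagents that add atoms: none
Why: Goldberg-type copper-catalysed amidation of a vinyl iodide; the diamine-ligated copper amidate inserts into the activated C2–I bond of the α-iodo enone and reductive elimination forms the enamide with the ring alkene in place, while the tertiary alcohol, oxirane and silyl-capped alkyne should tolerate carbonate at mild temperature.

Step 12
Reactants: 19 potassium (1E,3E)-5-oxopenta-1,3-dien-1-olate (glutaconaldehyde potassium salt)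
Product: 20 (2E,4E)-5-bromopenta-2,4-dienal
Conditions: PPh3, Br2, CH2Cl2, 0 °C; then 19, 0 °C to rt
Reagents that add atoms: bromine, BrBr
Why: deoxybromination of the enolate with Ph3PBr2 (the enolate oxygen binds phosphorus, bromide adds at the terminal carbon and Ph3PO is lost), the product settling as the more stable (2E,4E)-dienal.

Step 13
Reactants: 20 (2E,4E)-5-bromopenta-2,4-dienal
Product: 21 (2E,4E)-5-bromopenta-2,4-dienoic acid
Conditions: NaClO2, NaH2PO4, 2-methylbut-2-ene, t-BuOH/H2O, 0 °C to rt
Reagents that add atoms: sodium chlorite, [Na+].[O-]Cl=O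
Why: Pinnick oxidation; chlorous acid oxidises the aldehyde to the acid while 2-methylbut-2-ene traps hypochlorous acid, so the bromodiene stays intact.

Step 14
Reactants: 22 cyclopentane-1,3-dione
Product: 23 2-(hydroxyimino)cyclopentane-1,3-dione
Conditions: NaNO2, aq. HCl, 0 °C
Reagents that add atoms: sodium nitrite, [Na+].[O-]N=O
Why: C-nitrosation of the highly enolised 1,3-dione at C2 by nitrous acid, followed by tautomerisation to the oxime.

Step 15
Reactants: 23 2-(hydroxyimino)cyclopentane-1,3-dione
Product: 24 2-aminocyclopentane-1,3-dione hydrochloride (enol form: 2-amino-3-hydroxycyclopent-2-en-1-one hydrochloride)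
Conditions: H2 (1 atm), Pd/C, HCl, MeOH, rt
Reagents that add atoms: hydrogen chloride, Cl
Why: catalytic hydrogenation of an α-oximino ketone to the amine, which is trapped as its hydrochloride so that the aminodione cannot self-condense.

Step 16
Reactants: 21 (2E,4E)-5-bromopenta-2,4-dienoic acid; 24 2-aminocyclopentane-1,3-dione hydrochloride
Product: 26 (2E,4E)-5-bromo-N-(2-hydroxy-5-oxocyclopent-1-en-1-yl)penta-2,4-dienamide (lower fragment), via (2E,4E)-5-bromopenta-2,4-dienoyl chloride 25 (not isolated)
Conditions: (COCl)2, DMF (cat.), CH2Cl2, 0 °C to rt, evaporate; then 24, Et3N, THF, 0 °C to rt; dilute aq. HCl work-up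
Reagents that add atoms: none
Why: acid chloride formation and N-acylation of the amine freed from its hydrochloride; any enol ester formed at oxygen should shift to nitrogen or be cleaved on aqueous work-up, leaving the amide of the vinylogous acid.

Step 17
Reactants: 18 (2E,4E,6E,8R)-N-[(1S,5R,6R)-5-hydroxy-2-oxo-5-[(trimethylsilyl)ethynyl]-7-oxabicyclo[4.1.0]hept-3-en-3-yl]-8-methyldeca-2,4,6-trienamide
Product: 27 (2E,4E,6E,8R)-N-[(1S,5R,6R)-5-ethynyl-5-hydroxy-2-oxo-7-oxabicyclo[4.1.0]hept-3-en-3-yl]-8-methyldeca-2,4,6-trienamide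
Conditions: Bu4NF, AcOH, THF, 0 °C
Reagents that add atoms: none
Why: fluoride-induced protodesilylation of the alkynylsilane, buffered with acetic acid so that the base-sensitive epoxy ketone and enamide meet neither free alkoxide nor unbuffered fluoride.

Step 18
Reactants: 27 (2E,4E,6E,8R)-N-[(1S,5R,6R)-5-ethynyl-5-hydroxy-2-oxo-7-oxabicyclo[4.1.0]hept-3-en-3-yl]-8-methyldeca-2,4,6-trienamide
Product: 28 (2E,4E,6E,8R)-N-[(1S,5R,6R)-5-hydroxy-2-oxo-5-[(E)-2-(tributylstannyl)ethenyl]-7-oxabicyclo[4.1.0]hept-3-en-3-yl]-8-methyldeca-2,4,6-trienamide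
Conditions: Bu3SnH (1.1 equiv, slow addition), PdCl2(PPh3)2 (3 mol %, divalent palladium precatalyst), THF, −20 to 0 °C
Reagents that add atoms: tributyltin hydride, CCCC[SnH](CCCC)CCCC
Why: palladium-catalysed syn hydrostannation of a terminal alkyne; hydrogen and tin add to the same face with tin at the unhindered terminal carbon, away from the fully substituted carbinol carbon, giving the E vinylstannane faster than any reduction of the enone.

Step 19
Reactants: 28 (2E,4E,6E,8R)-N-[(1S,5R,6R)-5-hydroxy-2-oxo-5-[(E)-2-(tributylstannyl)ethenyl]-7-oxabicyclo[4.1.0]hept-3-en-3-yl]-8-methyldeca-2,4,6-trienamide; 26 (2E,4E)-5-bromo-N-(2-hydroxy-5-oxocyclopent-1-en-1-yl)penta-2,4-dienamide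
Product: 29 (2E,4E,6E,8R)-N-[(1S,5S,6R)-5-hydroxy-5-[(1E,3E,5E)-7-[(2-hydroxy-5-oxocyclopent-1-en-1-yl)amino]-7-oxohepta-1,3,5-trien-1-yl]-2-oxo-7-oxabicyclo[4.1.0]hept-3-en-3-yl]-8-methyldeca-2,4,6-trienamide (target CNP0596887.4)
Conditions: PdCl2(MeCN)2 (10 mol %, divalent palladium precatalyst), DMF, rt, argon, dark
Reagents that add atoms: none
Why: Stille cross-coupling; oxidative addition of the dienyl bromide to zerovalent palladium formed in situ, transmetalation from the vinylstannane and reductive elimination all proceed with retention of alkene geometry under neutral conditions that spare the oxirane, the tertiary alcohol and the acidic enol.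

**Compound list**

1 | ethynyl(trimethyl)silane (trimethylsilylacetylene) | C#C[Si](C)(C)C | starting material
2 | 4,4-dimethoxycyclohexa-2,5-dien-1-one | COC1(OC)C=CC(=O)C=C1 | starting material
3 | lithium (trimethylsilyl)acetylide | [Li+].[C-]#C[Si](C)(C)C | intermediate
4 | 4,4-dimethoxy-1-[(trimethylsilyl)ethynyl]cyclohexa-2,5-dien-1-ol | COC1(OC)C=CC(O)(C#C[Si](C)(C)C)C=C1 | intermediate
5 | 4-hydroxy-4-[(trimethylsilyl)ethynyl]cyclohexa-2,5-dien-1-one | O=C1C=CC(O)(C#C[Si](C)(C)C)C=C1 | intermediate
6 | (1S,5R,6R)-5-hydroxy-5-[(trimethylsilyl)ethynyl]-7-oxabicyclo[4.1.0]hept-3-en-2-one | C1=C[C@@](O)(C#C[Si](C)(C)C)[C@@H]2O[C@@H]2C1=O | intermediate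
7 | (1S,5R,6R)-5-hydroxy-3-iodo-5-[(trimethylsilyl)ethynyl]-7-oxabicyclo[4.1.0]hept-3-en-2-one | IC1=C[C@@](O)(C#C[Si](C)(C)C)[C@@H]2O[C@@H]2C1=O | intermediate
8 | ethyl (2E,4E)-hexa-2,4-dienoate (ethyl sorbate) | C/C=C/C=C/C(=O)OCC | starting material
9 | ethyl (2E,4E)-6-bromohexa-2,4-dienoate | BrC/C=C/C=C/C(=O)OCC | intermediate
10 | ethyl (2E,4E)-6-(diethoxyphosphoryl)hexa-2,4-dienoate | CCOC(=O)/C=C/C=C/CP(=O)(OCC)OCC | intermediate
11 | (R)-2-methylbutanoic acid | CC[C@@H](C)C(=O)O | starting material
12 | (R)-2-methylbutan-1-ol | CC[C@@H](C)CO | intermediate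
13 | (R)-2-methylbutanal | CC[C@@H](C)C=O | intermediate
14 | ethyl (2E,4E,6E,8R)-8-methyldeca-2,4,6-trienoate | CC[C@@H](C)/C=C/C=C/C=C/C(=O)OCC | intermediate
15 | (2E,4E,6E,8R)-8-methyldeca-2,4,6-trienoic acid | CC[C@@H](C)/C=C/C=C/C=C/C(=O)O | intermediate
16 | (2E,4E,6E,8R)-8-methyldeca-2,4,6-trienoic isobutyl carbonic anhydride | CC[C@@H](C)/C=C/C=C/C=C/C(=O)OC(=O)OCC(C)C | intermediate
17 | (2E,4E,6E,8R)-8-methyldeca-2,4,6-trienamide | CC[C@@H](C)/C=C/C=C/C=C/C(N)=O | intermediate
18 | (2E,4E,6E,8R)-N-[(1S,5R,6R)-5-hydroxy-2-oxo-5-[(trimethylsilyl)ethynyl]-7-oxabicyclo[4.1.0]hept-3-en-3-yl]-8-methyldeca-2,4,6-trienamide | CC[C@@H](C)/C=C/C=C/C=C/C(=O)NC1=C[C@@](O)(C#C[Si](C)(C)C)[C@@H]2O[C@@H]2C1=O | intermediate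
19 | potassium (1E,3E)-5-oxopenta-1,3-dien-1-olate (glutaconaldehyde potassium salt) | [K+].[O-]/C=C/C=C/C=O | starting material
20 | (2E,4E)-5-bromopenta-2,4-dienal | Br/C=C/C=C/C=O | intermediate
21 | (2E,4E)-5-bromopenta-2,4-dienoic acid | Br/C=C/C=C/C(=O)O | intermediate
22 | cyclopentane-1,3-dione | O=C1CCC(=O)C1 | starting material
23 | 2-(hydroxyimino)cyclopentane-1,3-dione | ON=C1C(=O)CCC1=O | intermediate
24 | 2-aminocyclopentane-1,3-dione hydrochloride (2-amino-3-hydroxycyclopent-2-en-1-one hydrochloride) | Cl.NC1=C(O)CCC1=O | intermediate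
25 | (2E,4E)-5-bromopenta-2,4-dienoyl chloride | Br/C=C/C=C/C(Cl)=O | intermediate
26 | (2E,4E)-5-bromo-N-(2-hydroxy-5-oxocyclopent-1-en-1-yl)penta-2,4-dienamide | Br/C=C/C=C/C(=O)NC1=C(O)CCC1=O | intermediate
27 | (2E,4E,6E,8R)-N-[(1S,5R,6R)-5-ethynyl-5-hydroxy-2-oxo-7-oxabicyclo[4.1.0]hept-3-en-3-yl]-8-methyldeca-2,4,6-trienamide | CC[C@@H](C)/C=C/C=C/C=C/C(=O)NC1=C[C@@](O)(C#C)[C@@H]2O[C@@H]2C1=O | intermediate
28 | (2E,4E,6E,8R)-N-[(1S,5R,6R)-5-hydroxy-2-oxo-5-[(E)-2-(tributylstannyl)ethenyl]-7-oxabicyclo[4.1.0]hept-3-en-3-yl]-8-methyldeca-2,4,6-trienamide | CC[C@@H](C)/C=C/C=C/C=C/C(=O)NC1=C[C@@](O)(/C=C/[Sn](CCCC)(CCCC)CCCC)[C@@H]2O[C@@H]2C1=O | intermediate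
29 | (2E,4E,6E,8R)-N-[(1S,5S,6R)-5-hydroxy-5-[(1E,3E,5E)-7-[(2-hydroxy-5-oxocyclopent-1-en-1-yl)amino]-7-oxohepta-1,3,5-trien-1-yl]-2-oxo-7-oxabicyclo[4.1.0]hept-3-en-3-yl]-8-methyldeca-2,4,6-trienamide | CC[C@@H](C)/C=C/C=C/C=C/C(=O)NC1=C[C@@](O)(/C=C/C=C/C=C/C(=O)NC2=C(O)CCC2=O)[C@@H]2O[C@@H]2C1=O | target

**Step count**

Total: 19 steps. Longest linear sequence: 9 steps (steps 5, 6, 8, 9, 10, 11, 17, 18 and 19, from ethyl sorbate 8). The core line from 1 and 2 is 8 steps.

**Steps most likely to fail**

Step 3 (proposed new method). The chiral amine may discriminate poorly between the two enantiotopic alkenes, iminium formation on the cross-conjugated dienone may be slow, or a second oxygen transfer may follow the first. The fallback uses known chemistry, sets out from compound 2 and comes back at compound 6, with the oxirane installed before the alkyne. Chiral phase-transfer nucleophilic epoxidation of 2 (tert-butyl hydroperoxide, aqueous NaOH, N-benzylcinchonidinium chloride or its cinchonine-derived pseudoenantiomer, toluene, 0 °C, enrichment by recrystallisation if needed) would give the epoxy quinone monoketal (1R,6S)-5,5-dimethoxy-7-oxabicyclo[4.1.0]hept-3-en-2-one F1. Addition of lithium (trimethylsilyl)acetylide 3 at −78 °C should occur on the face opposite the oxirane and give the syn hydroxy epoxide (1R,2R,6S)-5,5-dimethoxy-2-[(trimethylsilyl)ethynyl]-7-oxabicyclo[4.1.0]hept-3-en-2-ol F2. Mild acid hydrolysis of its ketal, as in step 2, would then deliver 6.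

Step 11. C–N bond formation with the sparingly soluble polyene amide may be slow, leaving time for base-induced degradation of the iodo epoxy enone (protodeiodination, desilylation). The fallback sets out from compound 7 and comes back at compound 18; it introduces nitrogen first and forms the amide bond afterwards. Copper-catalysed azidation of 7 (NaN3, CuI as monovalent copper, sodium ascorbate, N,N'-dimethylethylenediamine, aqueous ethanol, rt; the silyl-capped alkyne cannot undergo azide–alkyne cycloaddition) would give the vinyl azide (1S,5R,6R)-3-azido-5-hydroxy-5-[(trimethylsilyl)ethynyl]-7-oxabicyclo[4.1.0]hept-3-en-2-one F3. Staudinger reduction (PPh3, THF, then water) would pass through the iminophosphorane (1S,5R,6R)-5-hydroxy-5-[(trimethylsilyl)ethynyl]-3-[(triphenyl-λ5-phosphanylidene)amino]-7-oxabicyclo[4.1.0]hept-3-en-2-one F4, not isolated, to the amino enone (1S,5R,6R)-3-amino-5-hydroxy-5-[(trimethylsilyl)ethynyl]-7-oxabicyclo[4.1.0]hept-3-en-2-one F5. N-acylation of F5 in pyridine/CH2Cl2 at 0 °C with (2E,4E,6E,8R)-8-methyldeca-2,4,6-trienoyl chloride F6, made from acid 15 with oxalyl chloride and catalytic DMF, would give 18; the tertiary alcohol should not compete.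

Step 18. Tin may be delivered to the internal alkyne carbon beside the carbinol, and excess tin hydride may start to reduce the enone. The fallback sets out from compound 27 and comes back at compound 28; regiocontrol is written into the substrate. Bromination of the terminal alkyne (N-bromosuccinimide, catalytic AgNO3, acetone, rt) would give the bromoalkyne (2E,4E,6E,8R)-N-[(1S,5R,6R)-5-(bromoethynyl)-5-hydroxy-2-oxo-7-oxabicyclo[4.1.0]hept-3-en-3-yl]-8-methyldeca-2,4,6-trienamide F7. Palladium-catalysed hydrostannation of a 1-bromoalkyne with two equivalents of Bu3SnH (PdCl2(PPh3)2, THF, 0 °C) places tin on the halogen-bearing carbon and reduces the resulting vinyl bromide in the same flask, so only the E terminal vinylstannane 28 should form. This fallback addresses the regiochemistry only, not reduction of the enone.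

Further compounds
F1 | step 3 | (1R,6S)-5,5-dimethoxy-7-oxabicyclo[4.1.0]hept-3-en-2-one | C1=CC(=O)[C@@H]2O[C@@H]2C1(OC)OC
F2 | step 3 | (1R,2R,6S)-5,5-dimethoxy-2-[(trimethylsilyl)ethynyl]-7-oxabicyclo[4.1.0]hept-3-en-2-ol | C1=C[C@@](O)(C#C[Si](C)(C)C)[C@@H]2O[C@@H]2C1(OC)OC
F3 | step 11 | (1S,5R,6R)-3-azido-5-hydroxy-5-[(trimethylsilyl)ethynyl]-7-oxabicyclo[4.1.0]hept-3-en-2-one | [N-]=[N+]=NC1=C[C@@](O)(C#C[Si](C)(C)C)[C@@H]2O[C@@H]2C1=O
F4 | step 11 | (1S,5R,6R)-5-hydroxy-5-[(trimethylsilyl)ethynyl]-3-[(triphenyl-λ5-phosphanylidene)amino]-7-oxabicyclo[4.1.0]hept-3-en-2-one | c1ccc(cc1)P(c1ccccc1)(c1ccccc1)=NC1=C[C@@](O)(C#C[Si](C)(C)C)[C@@H]2O[C@@H]2C1=O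
F5 | step 11 | (1S,5R,6R)-3-amino-5-hydroxy-5-[(trimethylsilyl)ethynyl]-7-oxabicyclo[4.1.0]hept-3-en-2-one | NC1=C[C@@](O)(C#C[Si](C)(C)C)[C@@H]2O[C@@H]2C1=O
F6 | step 11 | (2E,4E,6E,8R)-8-methyldeca-2,4,6-trienoyl chloride | CC[C@@H](C)/C=C/C=C/C=C/C(Cl)=O
F7 | step 18 | (2E,4E,6E,8R)-N-[(1S,5R,6R)-5-(bromoethynyl)-5-hydroxy-2-oxo-7-oxabicyclo[4.1.0]hept-3-en-3-yl]-8-methyldeca-2,4,6-trienamide | CC[C@@H](C)/C=C/C=C/C=C/C(=O)NC1=C[C@@](O)(C#CBr)[C@@H]2O[C@@H]2C1=O
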